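**Assumption:** the SMILES is read as (4Z,6R,7R,8S,10R) in germacrane numbering (C1 ketone, C3–O–C10 bridge, C8 lactone oxygen, C6 ester) with an (E)-configured side-chain alkene.

## Retrosynthetic overview

1. Target 29 ⇒ macrocyclic C6 alcohol 22 + (Z)-2-(bromomethyl)but-2-enoic acid 26 (esterification, then CH2Br → CH2OH).
2. 22 ⇒ open-chain Z-enal 19 in one flask: ring-closing metathesis makes the 3-(bromomethyl)butenolide, then CrCl2 closes C6–C7 (ten-membered ring), setting C6 and C7 and unveiling the exocyclic methylene.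
3. 19 ⇒ furanone 15 + 2-(bromomethyl)acrylic acid 16; 15 ⇒ hydroxy ynone 14 by gold-catalysed 5-endo cyclisation.
4. 14 ⇒ hydroxy lactone 10 + silyl enyne 12 (acetylide opening); 10 ⇒ (S)-lactic acid via a Seebach dioxolanone (C10) and a catalyst-controlled alkenylation (C8).
5. Ring order: furanone first, then butenolide and ten-membered carbocycle together in the key step.

## Route

Step 1
Reactants: 1 (S)-lactic acid; 2 pivalaldehyde
Product: 3 (2S,5S)-2-tert-butyl-5-methyl-1,3-dioxolan-4-one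
Conditions: TsOH·H2O (cat.), H2SO4 (cat.), pentane, reflux, Dean–Stark; recrystallise at −78 °C
Reagents that add atoms: none
Why: Acid-catalysed acetalisation (Seebach self-regeneration of stereocentres) gives the cis dioxolanone under thermodynamic control, the acetal centre (2S) being set by the lactate centre.

Step 2
Reactants: 3 (2S,5S)-2-tert-butyl-5-methyl-1,3-dioxolan-4-one; 4 allyl bromide
Product: 6 (2S,5R)-2-tert-butyl-5-methyl-5-(prop-2-en-1-yl)-1,3-dioxolan-4-one, via lithium enolate 5 (not isolated)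
Conditions: LiN(iPr)2, THF, −78 °C; then 4, −78 → −30 °C
Reagents that add atoms: none
Why: Seebach enolate alkylation, in which allyl bromide enters trans to the tert-butyl group and so replaces the lactate hydrogen with retention, setting the quaternary centre (future C10, R).

Step 3
Reactants: 6 (2S,5R)-2-tert-butyl-5-methyl-5-(prop-2-en-1-yl)-1,3-dioxolan-4-one
Product: 8 2-[(2S,4R)-2-tert-butyl-4-methyl-5-oxo-1,3-dioxolan-4-yl]acetaldehyde, via ozonide 7 (not isolated)
Conditions: O3, CH2Cl2, −78 °C; then Me2S, −78 °C → rt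
Reagents that add atoms: ozone, [O-][O+]=O
Why: Ozonolysis with reductive work-up cleaves the only alkene present and leaves the acetal-ester and both stereocentres untouched.

Step 4
Reactants: 8 2-[(2S,4R)-2-tert-butyl-4-methyl-5-oxo-1,3-dioxolan-4-yl]acetaldehyde
Product: 10 (3R,5S)-5-[(1E)-hex-1-en-1-yl]-3-hydroxy-3-methyloxolan-2-one, via hydroxy dioxolanone 9 (not isolated)
Conditions: hex-1-yne, Cy2BH, toluene, 0 °C → rt; Et2Zn, −78 °C; (+)-MIB (5 mol%); 8, −10 °C; AcOH quench; then TsOH·H2O (5 mol%), CH2Cl2, rt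
Reagents that add atoms: hex-1-yne, C#CCCCC
Why: Amino-alcohol-catalysed alkenylzinc addition (Oppolzer–Walsh type) delivers the (E)-hexenyl group to the Re face of the aldehyde under catalyst control to set C8 (S), and the new hydroxyl then attacks the dioxolanone carbonyl (transacylative lactonisation) to give the γ-lactone with loss of the pivalaldehyde auxiliary.

Step 5
Reactants: 11 (2Z)-3-methylpent-2-en-4-yn-1-ol
Product: 12 tert-butyl(dimethyl){[(2Z)-3-methylpent-2-en-4-yn-1-yl]oxy}silane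
Conditions: TBSCl, imidazole, CH2Cl2, 0 °C → rt
Reagents that add atoms: tert-butyl(chloro)dimethylsilane (TBSCl), CC(C)(C)[Si](C)(C)Cl
Why: Standard silylation masks the Z-allylic hydroxyl, which would otherwise add to the alkyne (furan formation) during the later cyclisation.

Step 6
Reactants: 10 (3R,5S)-5-[(1E)-hex-1-en-1-yl]-3-hydroxy-3-methyloxolan-2-one; 12 tert-butyl(dimethyl){[(2Z)-3-methylpent-2-en-4-yn-1-yl]oxy}silane
Product: 14 (2Z,7R,9S,10E)-1-{[tert-butyl(dimethyl)silyl]oxy}-7,9-dihydroxy-3,7-dimethylpentadeca-2,10-dien-4-yn-6-one, via lithium acetylide 13 (not isolated)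
Conditions: 12 (2.4 equiv), n-BuLi (2.3 equiv), THF, −78 °C; then 10, −78 °C; AcOH quench
Reagents that add atoms: none
Why: Single addition of a lithium acetylide to a γ-lactone (the tetrahedral lithium hemiketal persists at −78 °C, the first equivalent of acetylide serving as base for the tertiary hydroxyl) gives the α′-hydroxy ynone without touching either stereocentre.

Step 7
Reactants: 14 (2Z,7R,9S,10E)-1-{[tert-butyl(dimethyl)silyl]oxy}-7,9-dihydroxy-3,7-dimethylpentadeca-2,10-dien-4-yn-6-one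
Product: 15 (2R)-5-[(2Z)-4-{[tert-butyl(dimethyl)silyl]oxy}but-2-en-2-yl]-2-[(2S,3E)-2-hydroxyoct-3-en-1-yl]-2-methylfuran-3(2H)-one
Conditions: Ph3PAuCl (5 mol%), AgOTf (5 mol%), toluene, rt
Reagents that add atoms: none
Why: Gold-catalysed 5-endo-dig oxa-cyclisation of the α′-hydroxy ynone by the tertiary hydroxyl gives the 3(2H)-furanone, the secondary C8 hydroxyl being able to reach the alkyne only through a seven-membered ring.

Step 8
Reactants: 15 (2R)-5-[(2Z)-4-{[tert-butyl(dimethyl)silyl]oxy}but-2-en-2-yl]-2-[(2S,3E)-2-hydroxyoct-3-en-1-yl]-2-methylfuran-3(2H)-one; 16 2-(bromomethyl)prop-2-enoic acid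
Product: 17 (2S,3E)-1-{(2R)-5-[(2Z)-4-{[tert-butyl(dimethyl)silyl]oxy}but-2-en-2-yl]-2-methyl-3-oxo-2,3-dihydrofuran-2-yl}oct-3-en-2-yl 2-(bromomethyl)prop-2-enoate
Conditions: DIC, DMAP (5 mol%), CH2Cl2, 0 °C
Reagents that add atoms: none
Why: Steglich esterification of the only free hydroxyl (C8) proceeds at the carboxyl group with retention at C8 and installs all four remaining lactone carbons.

Step 9
Reactants: 17 (2S,3E)-1-{(2R)-5-[(2Z)-4-{[tert-butyl(dimethyl)silyl]oxy}but-2-en-2-yl]-2-methyl-3-oxo-2,3-dihydrofuran-2-yl}oct-3-en-2-yl 2-(bromomethyl)prop-2-enoate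
Product: 18 (2S,3E)-1-{(2R)-5-[(2Z)-4-hydroxybut-2-en-2-yl]-2-methyl-3-oxo-2,3-dihydrofuran-2-yl}oct-3-en-2-yl 2-(bromomethyl)prop-2-enoate
Conditions: HF·pyridine, THF, 0 °C → rt
Reagents that add atoms: none
Why: Acidic fluoride desilylation removes the primary allylic silyl ether under conditions that spare the allylic bromide, the ester and the furanone.

Step 10
Reactants: 18 (2S,3E)-1-{(2R)-5-[(2Z)-4-hydroxybut-2-en-2-yl]-2-methyl-3-oxo-2,3-dihydrofuran-2-yl}oct-3-en-2-yl 2-(bromomethyl)prop-2-enoate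
Product: 19 (2S,3E)-1-{(2R)-2-methyl-3-oxo-5-[(2Z)-4-oxobut-2-en-2-yl]-2,3-dihydrofuran-2-yl}oct-3-en-2-yl 2-(bromomethyl)prop-2-enoate
Conditions: MnO2 (activated, excess), CH2Cl2, rt
Reagents that add atoms: none
Why: Chemoselective allylic alcohol oxidation under neutral conditions gives the Z-enal without Z/E isomerisation and without touching the allylic bromide.

Step 11
Reactants: 19 (2S,3E)-1-{(2R)-2-methyl-3-oxo-5-[(2Z)-4-oxobut-2-en-2-yl]-2,3-dihydrofuran-2-yl}oct-3-en-2-yl 2-(bromomethyl)prop-2-enoate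
Product: 22 (4Z,6R,7S,8S,10R)-6-hydroxy-1-oxo-3,10-epoxygermacra-2,4,11(13)-trien-12,8-olide, via bromomethyl butenolide 20 (not isolated), via allylchromium dichloride 21 (not isolated)
Conditions: second-generation Grubbs catalyst [(H2IMes)(PCy3)Cl2Ru=CHPh] (5 mol%), toluene (5 mM), 60 °C; then slow addition to CrCl2 (8 equiv), THF (2 mM final), rt; aq. NH4Cl
Reagents that add atoms: none
Why: Proposed new method: ring-closing metathesis of the hexenyl carbinol 2-(bromomethyl)acrylate gives the 3-(bromomethyl)butenolide with loss of hex-1-ene, and divalent chromium then inserts into the allylic C–Br bond so that the lactone-locked (E-type) allylchromium adds through C7 to the Z-enal in a chair Zimmerman–Traxler transition state on the face anti to the C8–C9 bond, closing the ten-membered ring, regenerating the exocyclic methylene and setting C6 (R) and C7 (trans-fused lactone, 6,7-anti); the closest known reactions are RCM of allylic 2-substituted acrylates to butenolides and Nozaki–Hiyama–Kishi/Barbier additions of 3-(bromomethyl)furan-2(5H)-ones to aldehydes, including macrocyclic variants.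

Step 12
Reactants: 23 acetaldehyde; 24 tert-butyl prop-2-enoate
Product: 25 tert-butyl 3-hydroxy-2-methylidenebutanoate (racemic)
Conditions: DABCO (20 mol%), neat, rt, 5–7 d
Reagents that add atoms: none
Why: Morita–Baylis–Hillman reaction; the carbinol centre is racemic but is destroyed in the next step.

Step 13
Reactants: 25 tert-butyl 3-hydroxy-2-methylidenebutanoate
Product: 26 (2Z)-2-(bromomethyl)but-2-enoic acid
Conditions: 48% aq. HBr, conc. H2SO4, 0 °C → rt
Reagents that add atoms: hydrogen bromide, Br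
Why: Acid-mediated allylic transposition (SN2′-type bromination of the Baylis–Hillman alcohol) gives the thermodynamically preferred trisubstituted alkene with the methyl trans to the carboxyl group, and the tert-butyl ester is cleaved under the same conditions.

Step 14
Reactants: 22 (4Z,6R,7S,8S,10R)-6-hydroxy-1-oxo-3,10-epoxygermacra-2,4,11(13)-trien-12,8-olide; 26 (2Z)-2-(bromomethyl)but-2-enoic acid
Product: 27 (4Z,6R,7R,8S,10R)-1-oxo-3,10-epoxygermacra-2,4,11(13)-trien-12,8-olid-6-yl (2Z)-2-(bromomethyl)but-2-enoate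
Conditions: DIC, DMAP (10 mol%), CH2Cl2, 0 °C → rt
Reagents that add atoms: none
Why: Steglich esterification acylates the single free (C6) hydroxyl with retention, the C7 descriptor changing from S to R only through the priority change at C6.

Step 15
Reactants: 27 (4Z,6R,7R,8S,10R)-1-oxo-3,10-epoxygermacra-2,4,11(13)-trien-12,8-olid-6-yl (2Z)-2-(bromomethyl)but-2-enoate
Product: 29 (4Z,6R,7R,8S,10R)-1-oxo-3,10-epoxygermacra-2,4,11(13)-trien-12,8-olid-6-yl (2E)-2-(hydroxymethyl)but-2-enoate, via formate ester 28 (not isolated)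
Conditions: HCO2Na, DMF, rt; then NaHCO3 (cat.), MeOH, 0 °C
Reagents that add atoms: sodium formate, [Na+].[O-]C=O
Why: Direct SN2 displacement of the primary allylic bromide by formate (a weak base and poor Michael donor) followed by mild methanolysis of the very labile formate releases the primary alcohol without touching the other esters, the α-methylene lactone or the alkene geometry.

## Compound list

1 | (S)-lactic acid | C[C@H](O)C(=O)O | starting material
2 | pivalaldehyde (2,2-dimethylpropanal) | CC(C)(C)C=O | starting material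
3 | (2S,5S)-2-tert-butyl-5-methyl-1,3-dioxolan-4-one | C[C@@H]1O[C@H](C(C)(C)C)OC1=O | intermediate
4 | allyl bromide (3-bromoprop-1-ene) | C=CCBr | starting material
5 | lithium (2S)-2-tert-butyl-5-methyl-1,3-dioxol-4-olate (lithium enolate of 3) | [Li+].CC1=C([O-])O[C@@H](C(C)(C)C)O1 | intermediate
6 | (2S,5R)-2-tert-butyl-5-methyl-5-(prop-2-en-1-yl)-1,3-dioxolan-4-one | C[C@]1(CC=C)O[C@H](C(C)(C)C)OC1=O | intermediate
7 | (2S,5R)-2-tert-butyl-5-methyl-5-(1,2,4-trioxolan-3-ylmethyl)-1,3-dioxolan-4-one (ozonide, both epimers at the trioxolane carbon) | C[C@]1(CC2OCOO2)O[C@H](C(C)(C)C)OC1=O | intermediate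
8 | 2-[(2S,4R)-2-tert-butyl-4-methyl-5-oxo-1,3-dioxolan-4-yl]acetaldehyde | C[C@]1(CC=O)O[C@H](C(C)(C)C)OC1=O | intermediate
9 | (2S,5R)-2-tert-butyl-5-[(2S,3E)-2-hydroxyoct-3-en-1-yl]-5-methyl-1,3-dioxolan-4-one | C[C@]1(C[C@H](O)/C=C/CCCC)O[C@H](C(C)(C)C)OC1=O | intermediate
10 | (3R,5S)-5-[(1E)-hex-1-en-1-yl]-3-hydroxy-3-methyloxolan-2-one | C[C@@]1(O)C[C@@H](/C=C/CCCC)OC1=O | intermediate
11 | (2Z)-3-methylpent-2-en-4-yn-1-ol | C#C/C(C)=C\CO | starting material
12 | tert-butyl(dimethyl){[(2Z)-3-methylpent-2-en-4-yn-1-yl]oxy}silane | C#C/C(C)=C\CO[Si](C)(C)C(C)(C)C | intermediate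
13 | lithium acetylide of 12 | [Li+].[C-]#C/C(C)=C\CO[Si](C)(C)C(C)(C)C | intermediate
14 | (2Z,7R,9S,10E)-1-{[tert-butyl(dimethyl)silyl]oxy}-7,9-dihydroxy-3,7-dimethylpentadeca-2,10-dien-4-yn-6-one | CCCC/C=C/[C@@H](O)C[C@@](C)(O)C(=O)C#C/C(C)=C\CO[Si](C)(C)C(C)(C)C | intermediate
15 | (2R)-5-[(2Z)-4-{[tert-butyl(dimethyl)silyl]oxy}but-2-en-2-yl]-2-[(2S,3E)-2-hydroxyoct-3-en-1-yl]-2-methylfuran-3(2H)-one | CCCC/C=C/[C@@H](O)C[C@@]1(C)OC(=CC1=O)/C(C)=C\CO[Si](C)(C)C(C)(C)C | intermediate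
16 | 2-(bromomethyl)prop-2-enoic acid | C=C(CBr)C(=O)O | starting material
17 | (2S,3E)-1-{(2R)-5-[(2Z)-4-{[tert-butyl(dimethyl)silyl]oxy}but-2-en-2-yl]-2-methyl-3-oxo-2,3-dihydrofuran-2-yl}oct-3-en-2-yl 2-(bromomethyl)prop-2-enoate | CCCC/C=C/[C@@H](OC(=O)C(=C)CBr)C[C@@]1(C)OC(=CC1=O)/C(C)=C\CO[Si](C)(C)C(C)(C)C | intermediate
18 | (2S,3E)-1-{(2R)-5-[(2Z)-4-hydroxybut-2-en-2-yl]-2-methyl-3-oxo-2,3-dihydrofuran-2-yl}oct-3-en-2-yl 2-(bromomethyl)prop-2-enoate | CCCC/C=C/[C@@H](OC(=O)C(=C)CBr)C[C@@]1(C)OC(=CC1=O)/C(C)=C\CO | intermediate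
19 | (2S,3E)-1-{(2R)-2-methyl-3-oxo-5-[(2Z)-4-oxobut-2-en-2-yl]-2,3-dihydrofuran-2-yl}oct-3-en-2-yl 2-(bromomethyl)prop-2-enoate | CCCC/C=C/[C@@H](OC(=O)C(=C)CBr)C[C@@]1(C)OC(=CC1=O)/C(C)=C\C=O | intermediate
20 | (5S)-3-(bromomethyl)-5-({(2R)-2-methyl-3-oxo-5-[(2Z)-4-oxobut-2-en-2-yl]-2,3-dihydrofuran-2-yl}methyl)furan-2(5H)-one | O=C1O[C@@H](C[C@@]2(C)OC(=CC2=O)/C(C)=C\C=O)C=C1CBr | intermediate
21 | dichloro{[(5S)-5-({(2R)-2-methyl-3-oxo-5-[(2Z)-4-oxobut-2-en-2-yl]-2,3-dihydrofuran-2-yl}methyl)-2-oxo-2,5-dihydrofuran-3-yl]methyl}chromium (trivalent chromium, THF ligands omitted) | O=C1O[C@@H](C[C@@]2(C)OC(=CC2=O)/C(C)=C\C=O)C=C1C[Cr](Cl)Cl | intermediate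
22 | (4Z,6R,7S,8S,10R)-6-hydroxy-1-oxo-3,10-epoxygermacra-2,4,11(13)-trien-12,8-olide (the C6 alcohol of the target) | C=C1C(=O)O[C@H]2C[C@@]3(C)OC(=CC3=O)/C(C)=C\[C@@H](O)[C@H]12 | intermediate
23 | acetaldehyde | CC=O | starting material
24 | tert-butyl prop-2-enoate (tert-butyl acrylate) | C=CC(=O)OC(C)(C)C | starting material
25 | tert-butyl 3-hydroxy-2-methylidenebutanoate (racemic) | CC(O)C(=C)C(=O)OC(C)(C)C | intermediate
26 | (2Z)-2-(bromomethyl)but-2-enoic acid | C/C=C(\CBr)C(=O)O | intermediate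
27 | (4Z,6R,7R,8S,10R)-1-oxo-3,10-epoxygermacra-2,4,11(13)-trien-12,8-olid-6-yl (2Z)-2-(bromomethyl)but-2-enoate | C=C1C(=O)O[C@H]2C[C@@]3(C)OC(=CC3=O)/C(C)=C\[C@@H](OC(=O)/C(=C/C)CBr)[C@H]12 | intermediate
28 | (4Z,6R,7R,8S,10R)-1-oxo-3,10-epoxygermacra-2,4,11(13)-trien-12,8-olid-6-yl (2E)-2-[(formyloxy)methyl]but-2-enoate | C=C1C(=O)O[C@H]2C[C@@]3(C)OC(=CC3=O)/C(C)=C\[C@@H](OC(=O)/C(=C/C)COC=O)[C@H]12 | intermediate
29 | (4Z,6R,7R,8S,10R)-1-oxo-3,10-epoxygermacra-2,4,11(13)-trien-12,8-olid-6-yl (2E)-2-(hydroxymethyl)but-2-enoate (CNP0323575.1) | C=C1C(=O)O[C@H]2C[C@@]3(C)OC(=CC3=O)/C(C)=C\[C@@H](OC(=O)/C(=C/C)CO)[C@H]12 | target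

## Step count and risks

Total step count: 15. Longest linear sequence: 12 steps (steps 1–4, 6–11, 14, 15, from (S)-lactic acid).

**Step 11 (most likely to fail).** The medium-ring allylation may give oligomers or the cis-fused lactone; facial selectivity at C7 rests on a transition-state argument, not on precedent for this ring system. The fallback sets out from lactone 10 and comes back at alcohol 22, closing the ring at C4=C5 by metathesis instead of at C6–C7 by allylation. Lactone 10 is opened with the lithium acetylide of 2-methylbut-1-en-3-yne to give the isopropenyl ynone diol F1. Cyclisation with Ph3PAuCl/AgOTf gives the 5-isopropenyl furanone F2, and DIC esterification with 16 gives the diene ester F3. RCM with the second-generation Grubbs catalyst gives the isolated bromomethyl butenolide F4. An intermolecular Barbier addition of F4 to acrolein (Zn dust, THF/aq. NH4Cl), which adds anti to the C8 substituent, gives the vinyl carbinol F5. RCM of F5 at high dilution with the second-generation Hoveyda–Grubbs catalyst [(H2IMes)Cl2Ru=CH(2-iPrO-C6H4)] closes the ring as the Z alkene and returns 22.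

**Step 4.** Catalyst control at C8 next to the quaternary dioxolanone carbon may be eroded, and the zinc alkoxide may transacylate early. The fallback sets out from aldehyde 8 and comes back at hydroxy dioxolanone 9, setting C8 by ketone reduction instead of C–C addition. (E)-Hex-1-enylmagnesium bromide is added to 8 at −78 °C to give the carbinol epimer mixture F6. Dess–Martin periodinane oxidises it to the enone F7. (R)-2-Methyl-CBS-oxazaborolidine with BH3·SMe2 reduces F7 under reagent control to 9, which lactonises to 10 with catalytic TsOH as in step 4.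

**Step 15.** Formate could attack in the SN2′ sense, or the methanolysis could touch the α-methylene lactone. The fallback sets out from acid 26 (joined later by alcohol 22) and comes back at target 29, installing the hydroxyl before the coupling and carrying it as a silyl ether. Acid 26 is treated with excess HCO2Na in DMF and then aqueous K2CO3 to give (2E)-2-(hydroxymethyl)but-2-enoic acid F8. TBSCl/imidazole followed by K2CO3 in MeOH–H2O (cleaving only the silyl ester) gives the silyl ether acid F9. DIC/DMAP coupling with 22 gives the silyl-protected target F10, and HF·pyridine returns 29.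

## Further compounds

F1 | step 11 | (6R,8S,9E)-6,8-dihydroxy-2,6-dimethyltetradeca-1,9-dien-3-yn-5-one | CCCC/C=C/[C@@H](O)C[C@@](C)(O)C(=O)C#CC(C)=C
F2 | step 11 | (2R)-2-[(2S,3E)-2-hydroxyoct-3-en-1-yl]-2-methyl-5-(prop-1-en-2-yl)furan-3(2H)-one | CCCC/C=C/[C@@H](O)C[C@@]1(C)OC(=CC1=O)C(C)=C
F3 | step 11 | (2S,3E)-1-[(2R)-2-methyl-3-oxo-5-(prop-1-en-2-yl)-2,3-dihydrofuran-2-yl]oct-3-en-2-yl 2-(bromomethyl)prop-2-enoate | CCCC/C=C/[C@@H](OC(=O)C(=C)CBr)C[C@@]1(C)OC(=CC1=O)C(C)=C
F4 | step 11 | (5S)-3-(bromomethyl)-5-{[(2R)-2-methyl-3-oxo-5-(prop-1-en-2-yl)-2,3-dihydrofuran-2-yl]methyl}furan-2(5H)-one | O=C1O[C@@H](C[C@@]2(C)OC(=CC2=O)C(C)=C)C=C1CBr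
F5 | step 11 | (4S,5S)-4-[(1R)-1-hydroxyprop-2-en-1-yl]-3-methylidene-5-{[(2R)-2-methyl-3-oxo-5-(prop-1-en-2-yl)-2,3-dihydrofuran-2-yl]methyl}oxolan-2-one | C=C1C(=O)O[C@@H](C[C@@]2(C)OC(=CC2=O)C(C)=C)[C@@H]1[C@H](O)C=C
F6 | step 4 | (2S,5R)-2-tert-butyl-5-[(3E)-2-hydroxyoct-3-en-1-yl]-5-methyl-1,3-dioxolan-4-one (both carbinol epimers) | C[C@]1(CC(O)/C=C/CCCC)O[C@H](C(C)(C)C)OC1=O
F7 | step 4 | (2S,5R)-2-tert-butyl-5-methyl-5-[(3E)-2-oxooct-3-en-1-yl]-1,3-dioxolan-4-one | C[C@]1(CC(=O)/C=C/CCCC)O[C@H](C(C)(C)C)OC1=O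
F8 | step 15 | (2E)-2-(hydroxymethyl)but-2-enoic acid | C/C=C(\CO)C(=O)O
F9 | step 15 | (2E)-2-({[tert-butyl(dimethyl)silyl]oxy}methyl)but-2-enoic acid | C/C=C(\CO[Si](C)(C)C(C)(C)C)C(=O)O
F10 | step 15 | (4Z,6R,7R,8S,10R)-1-oxo-3,10-epoxygermacra-2,4,11(13)-trien-12,8-olid-6-yl (2E)-2-({[tert-butyl(dimethyl)silyl]oxy}methyl)but-2-enoate | C=C1C(=O)O[C@H]2C[C@@]3(C)OC(=CC3=O)/C(C)=C\[C@@H](OC(=O)/C(=C/C)CO[Si](C)(C)C(C)(C)C)[C@H]12
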